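The 2,2-dimethyl-3-hydroxydihydropyran ring is traced back to a 2H-chromene, whose C3=C4 alkene later takes the C3 hydroxyl by asymmetric epoxidation and benzylic hydrogenolysis. The chromene is made in one operation from a 2,6-dihydroxybenzaldehyde and 2-methylprop-1-enylboronic acid. An amine-catalysed borono-Mannich transfer joins the formyl carbon (C4) to C3, and the ortho-quinone methide then formed closes by oxa-6π electrocyclisation from the phenolic oxygen (O1) to the dimethylated carbon (C2). The step exploits the ortho relation of O1 and C4 on the aromatic ring and the chelation of the C5 hydroxyl to the C6 acetyl group, which leaves O1 as the closing oxygen.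

Key step: step 2

Remark: chroman numbering (O1, C2, C3, C4, C4a, C5 to C8, C8a) is used for all bicyclic compounds; the stereocentre of the target is C3 and is read as (R); compounds 1, 3 and 9 are taken as catalogue chemicals.

Step 1
Reactants: 1 1-(2,4-dihydroxy-6-methoxyphenyl)ethan-1-one (2',4'-dihydroxy-6'-methoxyacetophenone)
Product: 2 3-acetyl-2,6-dihydroxy-4-methoxybenzaldehyde
Conditions: hexamethylenetetramine (1.1 equiv), AcOH, 95 °C; then 3 M aq. HCl, 80 °C
Reagents that add atoms: hexamethylenetetramine, C1N2CN3CN1CN(C2)C3; water, O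
Why: Duff reaction, in which the iminium electrophile from hexamethylenetetramine attacks ortho to a phenolic hydroxyl and the benzylamine is oxidised and hydrolysed to the aldehyde; attack is expected at C3', the only position flanked by two hydroxyls and the enol-type carbon of the free 4'-hydroxyl in the bond-fixed chelate of the 2'-hydroxyaryl ketone, as in the 3-formylation of 2,4-dihydroxyacetophenone.

Step 2
Reactants: 2 3-acetyl-2,6-dihydroxy-4-methoxybenzaldehyde; 3 (2-methylprop-1-en-1-yl)boronic acid
Product: 6 1-(5-hydroxy-7-methoxy-2,2-dimethyl-2H-chromen-6-yl)ethan-1-one, via allylic amine 4 (not isolated), via ortho-quinone methide 5 (not isolated)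
Conditions: 3 (2 equiv), Bn2NH (20 mol%), 1,4-dioxane, 90 °C
Reagents that add atoms: none
Why: In an amine-catalysed borono-Mannich reaction (Petasis type) the alkenyl group migrates from the phenoxide-bound boronate to the amine-activated formyl carbon, which makes the C4–C3 bond in 4. Thermal loss of Bn2NH from 4 gives ortho-quinone methide 5, whose oxa-6π electrocyclisation closes the six-membered pyran ring through the dienone oxygen, makes the O1–C2 bond, restores the aromatic ring and frees the amine for turnover. The closest known reaction is the amine-catalysed synthesis of 2H-chromenes from salicylaldehydes and alkenylboronic acids. No stereocentre is formed, because C2 carries two methyl groups and C3=C4 stays an alkene. The step needs closure through the oxygen para to the acetyl group and not through the one next to it; the hydrogen bond of that neighbouring hydroxyl to the acetyl carbonyl keeps it as the hydroxyl of 5 and leaves the other oxygen as the dienone oxygen, the preference also seen when 2,4-dihydroxyaryl ketones are annulated with enals. The electron-rich, chelated aldehyde should react slowly, so 3 is used in excess.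

Step 3
Reactants: 6 1-(5-hydroxy-7-methoxy-2,2-dimethyl-2H-chromen-6-yl)ethan-1-one
Product: 7 1-[(3R,4R)-3,4-epoxy-5-hydroxy-7-methoxy-2,2-dimethyl-3,4-dihydro-2H-chromen-6-yl]ethan-1-one
Conditions: (R,R)-(salen)MnCl (5 mol%; salen = N,N'-bis(3,5-di-tert-butylsalicylidene)cyclohexane-1,2-diamine dianion; trivalent manganese), mCPBA (2 equiv), NMO (5 equiv), CH2Cl2, −78 °C; cold aq. NaHCO3 work-up, filtration through basic alumina, used at once
Reagents that add atoms: mCPBA, OOC(=O)c1cccc(Cl)c1
Why: Jacobsen–Katsuki epoxidation, for which the cis, aryl-conjugated C3=C4 alkene of a 2,2-dimethylchromene is the privileged substrate class; the oxo species of pentavalent manganese from the (R,R)-catalyst should deliver oxygen to the face that gives the (3R,4R)-epoxide (the (S,S)-catalyst being the one that gives (3S,4S)-epoxychromans), so C3 is set under catalyst control, while the anhydrous low-temperature oxidant spares the hydrogen-bonded phenol and the aryl ketone.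

Step 4
Reactants: 7 1-[(3R,4R)-3,4-epoxy-5-hydroxy-7-methoxy-2,2-dimethyl-3,4-dihydro-2H-chromen-6-yl]ethan-1-one
Product: 8 1-[(3R)-3,5-dihydroxy-7-methoxy-2,2-dimethyl-3,4-dihydro-2H-chromen-6-yl]ethan-1-one
Conditions: H2 (1 atm), 10% Pd/C, K2CO3 (solid, 0.2 equiv), EtOAc, rt
Reagents that add atoms: none
Why: Catalytic hydrogenolysis of the benzylic C4–O bond of an aryl epoxide (as in the reduction of styrene oxides to 2-arylethanols) leaves the C3–O bond untouched, so the (3R) carbinol is retained while C4 becomes CH2, and the chelated aryl ketone should not be reduced at this pressure.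

Step 5
Reactants: 8 1-[(3R)-3,5-dihydroxy-7-methoxy-2,2-dimethyl-3,4-dihydro-2H-chromen-6-yl]ethan-1-one; 9 4-(tetrahydro-2H-pyran-2-yloxy)benzaldehyde
Product: 11 (E)-1-[(3R)-3,5-dihydroxy-7-methoxy-2,2-dimethyl-3,4-dihydro-2H-chromen-6-yl]-3-(4-hydroxyphenyl)prop-2-en-1-one, via tetrahydropyranyl chalcone 10 (not isolated)
Conditions: KOH (10 equiv), MeOH, rt; then 2 M aq. HCl to pH 1, MeOH, rt
Reagents that add atoms: none
Why: Claisen–Schmidt condensation, in which the methyl ketone enolate adds to the non-enolisable aldehyde and E1cB loss of water gives the thermodynamically favoured (E)-enone, held open as its phenoxide in the basic medium; acidification of the same flask then cleaves the tetrahydropyranyl acetal by acetal exchange with methanol, and the C3 carbinol is not touched.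

Compound list
1 | 1-(2,4-dihydroxy-6-methoxyphenyl)ethan-1-one | CC(=O)c1c(O)cc(O)cc1OC | starting material
2 | 3-acetyl-2,6-dihydroxy-4-methoxybenzaldehyde | CC(=O)c1c(O)c(C=O)c(O)cc1OC | intermediate
3 | (2-methylprop-1-en-1-yl)boronic acid | CC(C)=CB(O)O | starting material
4 | 1-{3-[1-(dibenzylamino)-3-methylbut-2-en-1-yl]-2,4-dihydroxy-6-methoxyphenyl}ethan-1-one (racemic, not isolated) | CC(=O)c1c(O)c(C(C=C(C)C)N(Cc2ccccc2)Cc2ccccc2)c(O)cc1OC | intermediate
5 | (2Z)-4-acetyl-3-hydroxy-5-methoxy-2-(3-methylbut-2-en-1-ylidene)cyclohexa-3,5-dien-1-one (not isolated) | CC(=O)C1=C(O)/C(=C/C=C(C)C)C(=O)C=C1OC | intermediate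
6 | 1-(5-hydroxy-7-methoxy-2,2-dimethyl-2H-chromen-6-yl)ethan-1-one | CC(=O)c1c(O)c2C=CC(C)(C)Oc2cc1OC | intermediate
7 | 1-[(3R,4R)-3,4-epoxy-5-hydroxy-7-methoxy-2,2-dimethyl-3,4-dihydro-2H-chromen-6-yl]ethan-1-one | CC(=O)c1c(O)c2[C@H]3O[C@H]3C(C)(C)Oc2cc1OC | intermediate
8 | 1-[(3R)-3,5-dihydroxy-7-methoxy-2,2-dimethyl-3,4-dihydro-2H-chromen-6-yl]ethan-1-one | CC(=O)c1c(O)c2C[C@@H](O)C(C)(C)Oc2cc1OC | intermediate
9 | 4-(tetrahydro-2H-pyran-2-yloxy)benzaldehyde (racemic) | O=Cc1ccc(OC2CCCCO2)cc1 | starting material
10 | (E)-1-[(3R)-3,5-dihydroxy-7-methoxy-2,2-dimethyl-3,4-dihydro-2H-chromen-6-yl]-3-[4-(tetrahydro-2H-pyran-2-yloxy)phenyl]prop-2-en-1-one (acetal carbon unassigned, not isolated) | COc1cc2c(c(O)c1C(=O)/C=C/c1ccc(OC3CCCCO3)cc1)C[C@@H](O)C(C)(C)O2 | intermediate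
11 | (E)-1-[(3R)-3,5-dihydroxy-7-methoxy-2,2-dimethyl-3,4-dihydro-2H-chromen-6-yl]-3-(4-hydroxyphenyl)prop-2-en-1-one | COc1cc2c(c(O)c1C(=O)/C=C/c1ccc(O)cc1)C[C@@H](O)C(C)(C)O2 | target

Total step count: 5
Longest linear sequence: 5 steps (1 to 2 to 6 to 7 to 8 to 11)

Steps most likely to fail

Step 2 (key step). The alkenyl transfer to the electron-rich, doubly hydrogen-bonded formyl group may be slow, so that protodeboronation of 3 outruns it. The fallback sets out from 2 and returns at 6, and makes the same two bonds in two operations. 2-Methylprop-1-enylmagnesium bromide (3.5 equiv, THF, −78 to 0 °C) should first form the bis-phenoxide and then add to the formyl group, the more electrophilic of the two deactivated carbonyls. This gives 1-[2,4-dihydroxy-3-(1-hydroxy-3-methylbut-2-en-1-yl)-6-methoxyphenyl]ethan-1-one F1. Warming with PPTS in toluene at 60 °C should ionise this doubly activated benzylic alcohol to ortho-quinone methide 5, which closes to chromene 6.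

Step 1. Formylation may take place at the other free ring position (C5', between hydroxyl and methoxyl), or a second formyl group may enter. The fallback sets out from 1 and returns at 2. MOMCl (1.05 equiv) and iPr2NEt in CH2Cl2 at 0 °C should protect the non-chelated 4'-hydroxyl to give 1-[2-hydroxy-6-methoxy-4-(methoxymethoxy)phenyl]ethan-1-one F2. Ortho-specific formylation with MgCl2, Et3N and paraformaldehyde in MeCN at reflux can then only reach C3', the single free position ortho to the remaining phenol, and should give 3-acetyl-2-hydroxy-4-methoxy-6-(methoxymethoxy)benzaldehyde F3. 2 M aq. HCl in THF at rt removes the acetal and gives 2.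

Step 3. The free phenol may be oxidised by the oxo-manganese species, or the very electron-rich epoxide may ring-open during work-up with help from the C5 hydroxyl. The fallback sets out from 6 and returns at 8. Ac2O, pyridine and DMAP in CH2Cl2 should give 6-acetyl-7-methoxy-2,2-dimethyl-2H-chromen-5-yl acetate F4, in which the phenol is masked and the arene is less electron-rich. Epoxidation under the conditions of step 3 should give (3R,4R)-6-acetyl-3,4-epoxy-7-methoxy-2,2-dimethyl-3,4-dihydro-2H-chromen-5-yl acetate F5. Hydrogenolysis as in step 4 should give (3R)-6-acetyl-3-hydroxy-7-methoxy-2,2-dimethyl-3,4-dihydro-2H-chromen-5-yl acetate F6, and K2CO3 in MeOH at rt removes the acetate to give 8.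

Further compounds
F1 | step 2 | 1-[2,4-dihydroxy-3-(1-hydroxy-3-methylbut-2-en-1-yl)-6-methoxyphenyl]ethan-1-one (racemic) | CC(=O)c1c(O)c(C(O)C=C(C)C)c(O)cc1OC
F2 | step 1 | 1-[2-hydroxy-6-methoxy-4-(methoxymethoxy)phenyl]ethan-1-one | CC(=O)c1c(O)cc(OCOC)cc1OC
F3 | step 1 | 3-acetyl-2-hydroxy-4-methoxy-6-(methoxymethoxy)benzaldehyde | CC(=O)c1c(O)c(C=O)c(OCOC)cc1OC
F4 | step 3 | 6-acetyl-7-methoxy-2,2-dimethyl-2H-chromen-5-yl acetate | CC(=O)c1c(OC(C)=O)c2C=CC(C)(C)Oc2cc1OC
F5 | step 3 | (3R,4R)-6-acetyl-3,4-epoxy-7-methoxy-2,2-dimethyl-3,4-dihydro-2H-chromen-5-yl acetate | CC(=O)c1c(OC(C)=O)c2[C@H]3O[C@H]3C(C)(C)Oc2cc1OC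
F6 | step 3 | (3R)-6-acetyl-3-hydroxy-7-methoxy-2,2-dimethyl-3,4-dihydro-2H-chromen-5-yl acetate | CC(=O)c1c(OC(C)=O)c2C[C@@H](O)C(C)(C)Oc2cc1OC
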